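- The closed stirred flask gave me oak, birch and alder, and in oak G stood at 2.51 times the charge of E, so I read each oak point as a pseudo-first-order time, the clock: time divided by ln(1/(1 − fraction of E turned into Q)).

| flask | E | G | X | remark | time |
|---|---|---|---|---|---|
| oak | 0.053 M | 0.133 M | 53 µM | run made earlier |  |
| birch | 0.053 M | 0.067 M | 53 µM | run made earlier |  |
| alder | 0.053 M | 0.10 M | 53 µM | run made earlier |  |
| beta | 0.053 M | 0.133 M (fed, over 1.60 min) | 53 µM | all but G at the start; G goes in evenly over 1.60 min, the run ends at 2.0 min | 2.0 min |
| gamma | 0.053 M | 0.133 M | 53 µM | a single well-mixed tank run continuously and read at steady state, 2.0 min in it on average |  |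
| delta | 0.053 M | 0.133 M | 53 µM | everything together in a closed stirred flask, run for 2.0 min | 2.0 min |
| epsilon | 0.053 M (fed, over 1.60 min) | 0.133 M | 53 µM | all but E at the start; E goes in evenly over 1.60 min, the run ends at 2.0 min | 2.0 min |

| run | time / s | Q / % |
|---|---|---|
| oak | 10.0 | 14 |
| oak | 15.0 | 19 |
| oak | 25.0 | 28 |
| oak | 40.0 | 34 |
| oak | 80.0 | 50 |
| birch | 10.0 | 12 |
| birch | 12.0 | 8 |
| birch | 20.0 | 19 |
| birch | 40.0 | 25 |
| birch | 60.0 | 30 |
| birch | 90.0 | 40 |
| alder | 15.0 | 12 |
| alder | 30.0 | 24 |
| alder | 50.0 | 37 |
| alder | 60.0 | 39 |
| alder | 80.0 | 41 |
| alder | 90.0 | 52 |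

(standard deviation of a reading: 2 percentage points)

- the stated concentrations are those of everything mixed, before any reaction; amounts are the same in each set-up
- the feed brings no volume worth counting
- the earlier runs were made in a closed, stirred flask

- the set-up with the highest amount of Q at the outlet or at the end, in percent of the E put in ("none" if the first two lie within 2 percentage points) (beta / gamma / delta / epsilon / none)
- amount of Q at the outlet or at the end, in percent of the E put in, beta
- amount of Q at the outlet or at the end, in percent of the E put in, gamma
- amount of Q at the outlet or at the end, in percent of the E put in, delta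
- amount of Q at the outlet or at the end, in percent of the E put in, epsilon

- Oak's clock was 76.1 s at 25.0 s and 115 s at 80.0 s, so as read it lengthened, by 39.3 s.
- For delta, holding the last clock gave my upper bound, one minus exp(−time/clock), 64.6%, because the clock had been lengthening.
- For the lower bound I used the stretched clock, the last clock lengthened at the same pace up to 120 s, 144 s, which gave 56.5%.
- A mixed tank turns a clock into x/(1 + x), with x the mean time over the clock, so gamma lay between 45.5% and 51.0%, below delta's bracket.
- In epsilon the fed E, and in beta the fed G, spends 72.0 s in the flask on average up to the end, less than the 120 s of delta, so with gamma below delta's bracket as well I committed to delta as best.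
- The forecast also named delta, with beta 50%, gamma 50%, delta 63% and epsilon 52%; its words were “Allowing for the sag, I take 63%”, which placed delta inside my bracket, above the lower end and below the upper.
- The flasks gave beta 47.9%, gamma 39.0%, delta 56.2% and epsilon 48.3%, so delta came first.

    E + X ⇌ D (K = 25.0 M⁻¹, k = 490 M⁻¹ s⁻¹)
    G + D → L (k = 400 M⁻¹ s⁻¹)
    L → X + Q (k = 2400 s⁻¹)
    E + Q → J (k = 0.220 M⁻¹ s⁻¹)

- Delta's own clock came to 145 s, against the stretched clock's 144 s, and its 56.2% lay 0.30 percentage points under my lower end. Gamma's 39.0% lay 6.5 points under the tank figure from that same clock. Delta had not come to rest at 120 s, with 9.21% of its E still there. The stretched clock carried to 20.0 min gives >99.9%, but ten times the time added 3.9 points, less than that E, and delta's Q ended at 60.1%.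

The data come from a simulation from invented constants.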